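The route reads the quinone's C2=C3 bond (C2 bears the furan, C3 is CH) as an aldol-condensation retron. C2 is the carbonyl carbon of a 2-acylfuran, C3 the methyl carbon of a methyl ketone, and C1 carries a methoxy group as latent quinone oxygen. In one operation the α-methoxy ketone and butynone undergo Michael addition, ring closure C3→C2, dehydration and tautomerisation to a 4-methoxyphenol, which oxidative demethylation turns into the quinone. The cyclisation precursor is an open-chain 2-methoxyhex-3-ene-1,5-dione hanging on the furan. Furan-3-carbaldehyde supplies the heterocycle, and an allylboration sets the stereocentre.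

Key step: step 5

Remark: quinone numbering is C1(=O), C2 (furyl), C3–H, C4(=O), C5–H, C6–H; compounds 2, 8 and (+)-Ipc2B(allyl) are taken as purchased; intermediate 9 is drawn as its cyclising (Z) isomer, unspecified at C-2.

Step 1
Reactants: 1 furan-3-carbaldehyde; 2 N,2-dimethoxy-N-methylacetamide
Product: 4 5-(2-methoxyacetyl)furan-3-carbaldehyde, via C5-lithiated hemiaminal alkoxide 3 (not isolated)
Conditions: morpholine, n-BuLi, THF, −78 °C; 1; s-BuLi, −78 °C; 2, −78 → 0 °C; aq. HCl work-up
Reagents that add atoms: none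
Why: In situ protection of the aldehyde as its lithium morpholine hemiaminal alkoxide shields the formyl group and C-2, so s-BuLi should metalate the remote α-position C-5 (α-amino alkoxide directed lithiation, the established way to 5-substituted 3-furaldehydes), and the furyllithium is acylated once through the chelated tetrahedral intermediate (Weinreb ketone synthesis).

Step 2
Reactants: 4 5-(2-methoxyacetyl)furan-3-carbaldehyde
Product: 5 1-{4-[(1R)-1-hydroxybut-3-en-1-yl]furan-2-yl}-2-methoxyethan-1-one
Conditions: (+)-Ipc2B(allyl), Et2O, −78 °C; then ethanolamine, rt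
Reagents that add atoms: (+)-B-allyldiisopinocampheylborane, C=CCB([C@H]1C[C@H]2C[C@H](C2(C)C)[C@@H]1C)[C@H]1C[C@H]2C[C@H](C2(C)C)[C@@H]1C
Why: Brown asymmetric allylboration: the (−)-α-pinene-derived reagent should deliver allyl to the Re face of the aldehyde through a chair Zimmerman–Traxler transition state, as it does with benzaldehyde (which it converts into (R)-1-phenylbut-3-en-1-ol), setting the (R) carbinol, while the much less electrophilic ketone is left alone at −78 °C.

Step 3
Reactants: 5 1-{4-[(1R)-1-hydroxybut-3-en-1-yl]furan-2-yl}-2-methoxyethan-1-one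
Product: 6 1-{4-[(1R)-1-hydroxy-4-methylpent-3-en-1-yl]furan-2-yl}-2-methoxyethan-1-one
Conditions: Hoveyda–Grubbs II (3 mol %), 2-methyl-2-butene/CH2Cl2, 40 °C
Reagents that add atoms: 2-methyl-2-butene, CC=C(C)C
Why: Olefin cross-metathesis of the terminal alkene with excess 2-methyl-2-butene exchanges CH2 for isopropylidene with loss of propene; furan, ketone and free alcohol are tolerated, and the trisubstituted product is a poor substrate for further metathesis.

Step 4
Reactants: 6 1-{4-[(1R)-1-hydroxy-4-methylpent-3-en-1-yl]furan-2-yl}-2-methoxyethan-1-one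
Product: 7 (1R)-1-[5-(2-methoxyacetyl)furan-3-yl]-4-methylpent-3-en-1-yl 3-methylbutanoate
Conditions: 3-methylbutanoyl chloride, Et3N, DMAP (cat.), CH2Cl2, 0 °C → rt
Reagents that add atoms: 3-methylbutanoyl chloride, CC(C)CC(=O)Cl
Why: DMAP-catalysed O-acylation of the secondary alcohol (nucleophilic catalysis) does not touch the C–O bond of the stereocentre, so the (R) configuration is retained.

Step 5
Reactants: 7 (1R)-1-[5-(2-methoxyacetyl)furan-3-yl]-4-methylpent-3-en-1-yl 3-methylbutanoate; 8 but-3-yn-2-one
Product: 11 (1R)-1-[5-(5-hydroxy-2-methoxyphenyl)furan-3-yl]-4-methylpent-3-en-1-yl 3-methylbutanoate, via Michael adduct enedione 9 (not isolated), via methoxycyclohexadienone 10 (not isolated)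
Conditions: KOt-Bu (1.05 equiv), THF/t-BuOH, −40 °C; 8 added slowly; then 40 °C; AcOH quench
Reagents that add atoms: none
Why: The only enolisable ketone position of 7 (C-2 of the methoxyacetyl group) is deprotonated and adds to the ynone (Michael addition); proton shuffling gives the vinylogous 1,5-diketone 9 as a delocalised anion whose E and Z forms interconvert. The minor methyl-ketone enolate of (Z)-9 then attacks the furyl ketone carbonyl (6-(enolendo)-exo-trig aldol), joining the former acetyl methyl carbon (quinone C3) to the former acyl carbon (quinone C2); E1cB loss of hydroxide gives dienone 10, which tautomerises irreversibly to the phenoxide of 11. The closest known reaction types are the Robinson annulation with an ethynyl ketone and the classical recyclisation of 2-methylpyrylium pseudobases (pent-2-ene-1,5-diones) to phenols. No new stereocentre survives: C-2 of 9 and C-6 of 10 are planarised on aromatisation, and the carbinol centre bears no acidic hydrogen. The step needs C- over O-cyclisation and attack by the methyl carbon only: O-closure to the 2H-pyranol is reversible, the other carbon nucleophiles would give three- or four-membered rings, and aromatisation drains the equilibrium; the hindered secondary ester should survive because the base is bulky and ends as the weakly basic phenoxide.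

Step 6
Reactants: 11 (1R)-1-[5-(5-hydroxy-2-methoxyphenyl)furan-3-yl]-4-methylpent-3-en-1-yl 3-methylbutanoate
Product: 12 (1R)-1-[5-(3,6-dioxocyclohexa-1,4-dien-1-yl)furan-3-yl]-4-methylpent-3-en-1-yl 3-methylbutanoate
Conditions: PhI(OAc)2 (1.1 equiv), MeCN/H2O 4:1, 0 °C
Reagents that add atoms: water, O
Why: Oxidative demethylation of a p-methoxyphenol by a λ3-iodane (ligand exchange at the phenol oxygen, attack of water at the methoxy-bearing para carbon, loss of methanol) should give the p-quinone much faster than any reaction at the furan, ester or trisubstituted alkene at 0 °C.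

Compound list
1 | furan-3-carbaldehyde | O=Cc1ccoc1 | starting material
2 | N,2-dimethoxy-N-methylacetamide | COCC(=O)N(C)OC | starting material
3 | lithium (5-lithiofuran-3-yl)(morpholin-4-yl)methanolate | [Li]c1cc(C(O[Li])N2CCOCC2)co1 | intermediate
4 | 5-(2-methoxyacetyl)furan-3-carbaldehyde | COCC(=O)c1cc(C=O)co1 | intermediate
5 | 1-{4-[(1R)-1-hydroxybut-3-en-1-yl]furan-2-yl}-2-methoxyethan-1-one | C=CC[C@@H](O)c1coc(C(=O)COC)c1 | intermediate
6 | 1-{4-[(1R)-1-hydroxy-4-methylpent-3-en-1-yl]furan-2-yl}-2-methoxyethan-1-one | CC(C)=CC[C@@H](O)c1coc(C(=O)COC)c1 | intermediate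
7 | (1R)-1-[5-(2-methoxyacetyl)furan-3-yl]-4-methylpent-3-en-1-yl 3-methylbutanoate | CC(C)=CC[C@@H](OC(=O)CC(C)C)c1coc(C(=O)COC)c1 | intermediate
8 | but-3-yn-2-one | CC(=O)C#C | starting material
9 | (1R)-1-{5-[(3Z)-2-methoxy-5-oxohex-3-enoyl]furan-3-yl}-4-methylpent-3-en-1-yl 3-methylbutanoate (both C-2 epimers) | CC(C)=CC[C@@H](OC(=O)CC(C)C)c1coc(C(=O)C(OC)/C=C\C(C)=O)c1 | intermediate
10 | (1R)-1-[5-(6-methoxy-3-oxocyclohexa-1,4-dien-1-yl)furan-3-yl]-4-methylpent-3-en-1-yl 3-methylbutanoate | CC(C)=CC[C@@H](OC(=O)CC(C)C)c1coc(C2=CC(=O)C=CC2OC)c1 | intermediate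
11 | (1R)-1-[5-(5-hydroxy-2-methoxyphenyl)furan-3-yl]-4-methylpent-3-en-1-yl 3-methylbutanoate | CC(C)=CC[C@@H](OC(=O)CC(C)C)c1coc(-c2cc(O)ccc2OC)c1 | intermediate
12 | (1R)-1-[5-(3,6-dioxocyclohexa-1,4-dien-1-yl)furan-3-yl]-4-methylpent-3-en-1-yl 3-methylbutanoate | CC(C)=CC[C@@H](OC(=O)CC(C)C)c1coc(C2=CC(=O)C=CC2=O)c1 | target

Total step count: 6. Longest linear sequence: 6 steps (from furan-3-carbaldehyde).

Steps most likely to fail

Step 5. The ynone may oligomerise or be O-alkylated, or the stabilised pentadienyl-type anion of the Michael adduct may stall without closing onto the ketone. The fallback sets out from 7 and builds the ring stepwise at the saturated level. Base-catalysed conjugate addition of 7 to methyl vinyl ketone (cat. KOt-Bu, THF/t-BuOH, 0 °C) should give (1R)-1-[5-(2-methoxy-5-oxohexanoyl)furan-3-yl]-4-methylpent-3-en-1-yl 3-methylbutanoate F1. Pyrrolidine/AcOH-mediated aldol condensation then closes the same C2–C3 bond to the cyclohexenone (1R)-1-[5-(6-methoxy-3-oxocyclohex-1-en-1-yl)furan-3-yl]-4-methylpent-3-en-1-yl 3-methylbutanoate F2. Kinetic enolisation (LiHMDS, TMSCl, −78 °C) gives the silyl dienol ether (1R)-1-{5-[6-methoxy-3-(trimethylsilyloxy)cyclohexa-1,3-dien-1-yl]furan-3-yl}-4-methylpent-3-en-1-yl 3-methylbutanoate F3. Saegusa–Ito dehydrogenation (Pd(OAc)2, MeCN) leads to dienone 10, which tautomerises, and the route is rejoined at 11.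

Step 1. Metalation may be incomplete or unselective between C-2 and C-5, or the furyllithium may be quenched by proton transfer from the amide. The fallback sets out from 1 and builds the side chain first. Allylboration of 1 with (+)-Ipc2B(allyl) gives (1R)-1-(furan-3-yl)but-3-en-1-ol F4. Cross-metathesis with 2-methyl-2-butene gives (1R)-1-(furan-3-yl)-4-methylpent-3-en-1-ol F5. Acylation with 3-methylbutanoyl chloride gives (1R)-1-(furan-3-yl)-4-methylpent-3-en-1-yl 3-methylbutanoate F6. Sterically controlled iridium-catalysed C–H borylation ([Ir(OMe)(cod)]2, dtbpy, B2pin2) at the α-position remote from the substituent gives (1R)-4-methyl-1-[5-(4,4,5,5-tetramethyl-1,3,2-dioxaborolan-2-yl)furan-3-yl]pent-3-en-1-yl 3-methylbutanoate F7. Acylative Suzuki–Miyaura coupling with methoxyacetyl chloride (Pd(PPh3)4, anhydrous K3PO4, toluene) rejoins the route at 7.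

Step 6. The electron-rich furan may be over-oxidised, or the product quinone may degrade in the aqueous oxidising medium. The fallback sets out from 11 and separates oxidation from unmasking. Oxidation in anhydrous methanol (PhI(OAc)2, MeOH, −20 °C) should stop at the quinone monoketal (1R)-1-[5-(6,6-dimethoxy-3-oxocyclohexa-1,4-dien-1-yl)furan-3-yl]-4-methylpent-3-en-1-yl 3-methylbutanoate F8, which is isolated. It is then hydrolysed without oxidant (aqueous oxalic acid, THF) to rejoin the route at 12.

Further compounds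
F1 | step 5 | (1R)-1-[5-(2-methoxy-5-oxohexanoyl)furan-3-yl]-4-methylpent-3-en-1-yl 3-methylbutanoate | CC(C)=CC[C@@H](OC(=O)CC(C)C)c1coc(C(=O)C(OC)CCC(C)=O)c1
F2 | step 5 | (1R)-1-[5-(6-methoxy-3-oxocyclohex-1-en-1-yl)furan-3-yl]-4-methylpent-3-en-1-yl 3-methylbutanoate | CC(C)=CC[C@@H](OC(=O)CC(C)C)c1coc(C2=CC(=O)CCC2OC)c1
F3 | step 5 | (1R)-1-{5-[6-methoxy-3-(trimethylsilyloxy)cyclohexa-1,3-dien-1-yl]furan-3-yl}-4-methylpent-3-en-1-yl 3-methylbutanoate | CC(C)=CC[C@@H](OC(=O)CC(C)C)c1coc(C2=CC(O[Si](C)(C)C)=CCC2OC)c1
F4 | step 1 | (1R)-1-(furan-3-yl)but-3-en-1-ol | C=CC[C@@H](O)c1ccoc1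
F5 | step 1 | (1R)-1-(furan-3-yl)-4-methylpent-3-en-1-ol | CC(C)=CC[C@@H](O)c1ccoc1
F6 | step 1 | (1R)-1-(furan-3-yl)-4-methylpent-3-en-1-yl 3-methylbutanoate | CC(C)=CC[C@@H](OC(=O)CC(C)C)c1ccoc1
F7 | step 1 | (1R)-4-methyl-1-[5-(4,4,5,5-tetramethyl-1,3,2-dioxaborolan-2-yl)furan-3-yl]pent-3-en-1-yl 3-methylbutanoate | CC(C)=CC[C@@H](OC(=O)CC(C)C)c1coc(B2OC(C)(C)C(C)(C)O2)c1
F8 | step 6 | (1R)-1-[5-(6,6-dimethoxy-3-oxocyclohexa-1,4-dien-1-yl)furan-3-yl]-4-methylpent-3-en-1-yl 3-methylbutanoate | CC(C)=CC[C@@H](OC(=O)CC(C)C)c1coc(C2=CC(=O)C=CC2(OC)OC)c1
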